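The tetrahydropyran ring (O1, C2 with the arylethyl chain, C3, C4 with OH, C5, C6 with the aryl group) is cut into two three-atom pieces, O1–C2–C3 and C4–C5–C6. The key step joins them as a flat ring: the methyl enolate of O-benzylzingerone (C3) is acylated by an arylpropiolic ester (C4), and the ynedione closes in the same flask by 6-endo attack of the C2 enol oxygen on the aryl-bearing alkyne carbon C6, giving a 2,6-disubstituted 4-pyranone. It exploits the 1,3-dioxygen pattern O1/C4–OH and the oxygen- and aryl-bearing C6. Enantioselective cis-hydrogenation of this heteroarene sets C2 and C6, hydride reduction sets C4, and hydrogenolysis frees the phenols.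

Key step: step 5

Remark: ring positions are called O1, C2 (arylethyl-bearing), C3, C4, C5, C6 (aryl-bearing) in every cyclic compound, whatever the systematic numbering would be; zingerone (1) and 3,4-dihydroxy-5-methoxybenzaldehyde (3) are taken as purchasable.
Remark: the sense of induction of the catalyst in step 6 cannot be fixed in advance; a trial run would show which enantiomer of the ligand is to be taken.

Step 1
Reactants: 1 zingerone [4-(4-hydroxy-3-methoxyphenyl)butan-2-one]
Product: 2 4-[4-(benzyloxy)-3-methoxyphenyl]butan-2-one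
Conditions: BnBr, K2CO3, acetone, reflux
Reagents that add atoms: benzyl bromide, BrCc1ccccc1
Why: Williamson ether synthesis, in which the phenoxide is alkylated under carbonate conditions that should leave the methyl ketone untouched.

Step 2
Reactants: 3 3,4-dihydroxy-5-methoxybenzaldehyde
Product: 4 3,4-bis(benzyloxy)-5-methoxybenzaldehyde
Conditions: BnBr (2.3 equiv), K2CO3, DMF, 60 °C
Reagents that add atoms: benzyl bromide, BrCc1ccccc1
Why: Twofold Williamson etherification of the catechol hydroxyls, to which the aldehyde is inert.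

Step 3
Reactants: 4 3,4-bis(benzyloxy)-5-methoxybenzaldehyde
Product: 5 1,2-bis(benzyloxy)-5-(2,2-dibromoethenyl)-3-methoxybenzene
Conditions: CBr4, PPh3, Zn dust, CH2Cl2, 0 °C to rt
Reagents that add atoms: carbon tetrabromide, BrC(Br)(Br)Br
Why: First stage of the Corey–Fuchs sequence, a Wittig-type olefination of the aldehyde by the dibromomethylene ylide formed from CBr4, PPh3 and zinc.

Step 4
Reactants: 5 1,2-bis(benzyloxy)-5-(2,2-dibromoethenyl)-3-methoxybenzene
Product: 7 methyl 3-[3,4-bis(benzyloxy)-5-methoxyphenyl]prop-2-ynoate, via lithium arylacetylide 6 (not isolated)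
Conditions: n-BuLi (2.2 equiv), THF, −78 °C; ClCO2Me, −78 to 0 °C
Reagents that add atoms: methyl chloroformate, COC(=O)Cl
Why: Second stage of the Corey–Fuchs sequence, in which bromine–lithium exchange and Fritsch–Buttenberg–Wiechell rearrangement give the lithium acetylide, which is C-acylated by the chloroformate.

Step 5
Reactants: 2 4-[4-(benzyloxy)-3-methoxyphenyl]butan-2-one; 7 methyl 3-[3,4-bis(benzyloxy)-5-methoxyphenyl]prop-2-ynoate
Product: 10 6-[3,4-bis(benzyloxy)-5-methoxyphenyl]-2-{2-[4-(benzyloxy)-3-methoxyphenyl]ethyl}-4H-pyran-4-one, via lithium enolate 8 (not isolated), via ynedione 9 (not isolated)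
Conditions: LiN(i-Pr)2 (2.0 equiv), 2 (2.0 equiv), THF, −78 °C; 7 (1.0 equiv), −78 to 0 °C; then HCl (4 M in dioxane), rt
Reagents that add atoms: none
Why: Kinetic deprotonation of the methyl group of 2 gives enolate 8, whose carbon (C3) attacks the ester carbonyl (C4) of 7 and expels methoxide to give ynedione 9 as its lithium enolate (Claisen condensation); on acidification the enol oxygen on C2 (O1) adds to the alkyne carbon C6 of the protonated ynone, and tautomerisation gives the 4-pyranone. The closest known reaction type is the classical 4-pyranone synthesis from ketone enolates and arylpropiolic esters through acetylenic 1,3-diketones. The one ring is closed in the 6-endo-dig mode, as an oxa-Michael addition of the enol oxygen. No stereocenter is formed; C2, C4 and C6 stay trigonal and are set in steps 6 and 7. Three selectivities are needed: enolisation at the methyl and not the methylene group (kinetic base at −78 °C), acylation at C4 and not conjugate addition at C6 (lithium enolate at low temperature, and a C6 that is deactivated and shielded by the trioxygenated aryl group), and 6-endo over 5-exo closure (acid activation places the positive charge on the aryl-stabilised C6, and the product is the aromatic pyranone).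

Step 6
Reactants: 10 6-[3,4-bis(benzyloxy)-5-methoxyphenyl]-2-{2-[4-(benzyloxy)-3-methoxyphenyl]ethyl}-4H-pyran-4-one
Product: 12 (2S,6S)-6-[3,4-bis(benzyloxy)-5-methoxyphenyl]-2-{2-[4-(benzyloxy)-3-methoxyphenyl]ethyl}oxan-4-one (2,6-cis), via (2S)-2,3-dihydropyranone 11 (not isolated)
Conditions: H2 (100 bar), Ru(cod)(2-methylallyl)2 (5 mol%), 1,3-bis[1-(naphthalen-1-yl)ethyl]imidazolinium tetrafluoroborate [SINpEt·HBF4, 10 mol%, the enantiomer that gives the (2S,6S) configuration], KOt-Bu (15 mol%), toluene, 25 °C
Reagents that add atoms: none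
Why: Proposed new method: the chiral ruthenium–bis(carbene) hydride is expected to bind one face of the flat pyranone and to add the first H2 across the more accessible, alkyl-substituted C2=C3 bond under catalyst control (C2, S), after which dihydropyranone 11 should take up the second H2 at C5=C6 on the face that already carries the C2 hydrogen, so that aryl and arylethyl groups end up cis (C6, S), while the saturated dialkyl ketone is expected to be reduced more slowly than the conjugated C=C bonds and so to persist; the closest known reaction type is the ruthenium–carbene-catalysed asymmetric hydrogenation of flavones and chromones (benzo-fused 4-pyranones) and of 2,5-disubstituted furans to cis-tetrahydrofurans, which has not been shown on monocyclic 2,6-disubstituted 4-pyranones.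

Step 7
Reactants: 12 (2S,6S)-6-[3,4-bis(benzyloxy)-5-methoxyphenyl]-2-{2-[4-(benzyloxy)-3-methoxyphenyl]ethyl}oxan-4-one
Product: 13 (2S,4R,6S)-6-[3,4-bis(benzyloxy)-5-methoxyphenyl]-2-{2-[4-(benzyloxy)-3-methoxyphenyl]ethyl}oxan-4-ol (all-cis)
Conditions: NaBH4, MeOH/THF, −20 °C
Reagents that add atoms: none
Why: Borohydride reduction in which the small hydride attacks the chair ketone (both substituents equatorial) along the axial trajectory, so that the new C4 hydroxyl should be equatorial and cis to both substituents (C4, R, substrate control).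

Step 8
Reactants: 13 (2S,4R,6S)-6-[3,4-bis(benzyloxy)-5-methoxyphenyl]-2-{2-[4-(benzyloxy)-3-methoxyphenyl]ethyl}oxan-4-ol
Product: 14 (2S,4R,6S)-6-(3,4-dihydroxy-5-methoxyphenyl)-2-[2-(4-hydroxy-3-methoxyphenyl)ethyl]oxan-4-ol (CNP0399218.1)
Conditions: H2 (1 atm), Pd/C (10%), EtOAc/MeOH, rt
Reagents that add atoms: none
Why: Hydrogenolysis of the three aryl benzyl ethers, which should be much faster than cleavage of the cyclic benzylic C6–O1 bond and does not touch the stereocenters.

Compound list
1 | zingerone, 4-(4-hydroxy-3-methoxyphenyl)butan-2-one | CC(=O)CCc1ccc(O)c(OC)c1 | starting material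
2 | 4-[4-(benzyloxy)-3-methoxyphenyl]butan-2-one | CC(=O)CCc1ccc(OCc2ccccc2)c(OC)c1 | intermediate
3 | 3,4-dihydroxy-5-methoxybenzaldehyde | O=Cc1cc(O)c(O)c(OC)c1 | starting material
4 | 3,4-bis(benzyloxy)-5-methoxybenzaldehyde | O=Cc1cc(OCc2ccccc2)c(OCc2ccccc2)c(OC)c1 | intermediate
5 | 1,2-bis(benzyloxy)-5-(2,2-dibromoethenyl)-3-methoxybenzene | BrC(Br)=Cc1cc(OCc2ccccc2)c(OCc2ccccc2)c(OC)c1 | intermediate
6 | lithium [3,4-bis(benzyloxy)-5-methoxyphenyl]acetylide | [Li]C#Cc1cc(OCc2ccccc2)c(OCc2ccccc2)c(OC)c1 | intermediate (not isolated)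
7 | methyl 3-[3,4-bis(benzyloxy)-5-methoxyphenyl]prop-2-ynoate | COC(=O)C#Cc1cc(OCc2ccccc2)c(OCc2ccccc2)c(OC)c1 | intermediate
8 | lithium 4-[4-(benzyloxy)-3-methoxyphenyl]but-1-en-2-olate (methyl-side enolate of 2) | [Li]OC(=C)CCc1ccc(OCc2ccccc2)c(OC)c1 | intermediate (not isolated)
9 | 1-[3,4-bis(benzyloxy)-5-methoxyphenyl]-7-[4-(benzyloxy)-3-methoxyphenyl]hept-1-yne-3,5-dione | O=C(CCc1ccc(OCc2ccccc2)c(OC)c1)CC(=O)C#Cc1cc(OCc2ccccc2)c(OCc2ccccc2)c(OC)c1 | intermediate (not isolated)
10 | 6-[3,4-bis(benzyloxy)-5-methoxyphenyl]-2-{2-[4-(benzyloxy)-3-methoxyphenyl]ethyl}-4H-pyran-4-one | O=C1C=C(CCc2ccc(OCc3ccccc3)c(OC)c2)OC(c2cc(OCc3ccccc3)c(OCc3ccccc3)c(OC)c2)=C1 | intermediate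
11 | (2S)-6-[3,4-bis(benzyloxy)-5-methoxyphenyl]-2-{2-[4-(benzyloxy)-3-methoxyphenyl]ethyl}-2,3-dihydro-4H-pyran-4-one | COc1cc(CC[C@H]2CC(=O)C=C(c3cc(OCc4ccccc4)c(OCc4ccccc4)c(OC)c3)O2)ccc1OCc1ccccc1 | intermediate (not isolated)
12 | (2S,6S)-6-[3,4-bis(benzyloxy)-5-methoxyphenyl]-2-{2-[4-(benzyloxy)-3-methoxyphenyl]ethyl}oxan-4-one | COc1cc(CC[C@H]2CC(=O)C[C@@H](c3cc(OCc4ccccc4)c(OCc4ccccc4)c(OC)c3)O2)ccc1OCc1ccccc1 | intermediate
13 | (2S,4R,6S)-6-[3,4-bis(benzyloxy)-5-methoxyphenyl]-2-{2-[4-(benzyloxy)-3-methoxyphenyl]ethyl}oxan-4-ol | COc1cc(CC[C@H]2C[C@@H](O)C[C@@H](c3cc(OCc4ccccc4)c(OCc4ccccc4)c(OC)c3)O2)ccc1OCc1ccccc1 | intermediate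
14 | (2S,4R,6S)-6-(3,4-dihydroxy-5-methoxyphenyl)-2-[2-(4-hydroxy-3-methoxyphenyl)ethyl]oxan-4-ol | COc1cc(CC[C@H]2C[C@@H](O)C[C@@H](c3cc(O)c(O)c(OC)c3)O2)ccc1O | target

Total step count: 8. Longest linear sequence: 7 steps (3 → 4 → 5 → 7 → 10 → 12 → 13 → 14).

Steps most likely to fail

Step 6 (proposed new method). The two enone halves of the pyranone are nearly mirror-related, so discrimination between the two faces may be poor. A competing first reduction at the aryl-substituted double bond could lower the enantiomeric excess. A catalyst-controlled second addition could give the 2,6-trans isomer, and residual base could open dihydropyranone 11 by retro-oxa-Michael reaction and erode C2. Over-reduction of the ketone is also possible. The fallback uses known chemistry, sets out from pyranone 10 and comes back at alcohol 13. Hydrogenation over Pd/C in the presence of ethylenediamine (H2, 1 atm, THF), which saturates C=C bonds but spares aryl benzyl ethers, should give the racemic 2,6-cis oxan-4-one F1. NaBH4 should then give the racemic all-cis oxan-4-ol F2. Esterification with (S)-2-methoxy-2-phenylacetic acid (DCC, DMAP, CH2Cl2, 0 °C) should give two diastereomers, the (2S,4R,6S) ester F3 and the (2R,4S,6R) ester F4, to be separated by chromatography or crystallisation. LiOH (THF/H2O) on the (2S,4R,6S) ester F3 returns alcohol 13.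

Step 5. The enolate carbon may add in conjugate fashion to C6 of the alkynoate (leading to 2-pyranone-type products) or attack the liberated ynone a second time. Proton transfer may shift the enolate to the methylene side, and closure may go 5-exo. The fallback sets out from dibromoalkene 5 and ketone 2 and comes back at pyranone 10. Acetylide 6, made from 5 as in step 4, is trapped with N-methoxy-N-methylcarbamoyl chloride (CON(C)C(Cl)=O) to give the alkynyl N-methoxy-N-methylamide F5. Enolate 8 adds to the amide F5 to give the chelated lithium tetrahedral adduct F6, which should be stable until the quench, so that no free ynone or ynedione meets the enolate. HCl in dioxane then releases ynedione 9 from the adduct F6 and closes it to 10.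

Step 8. Hydrogenolysis may also open the ring at the benzylic C6–O1 bond, which the para-oxygenated aryl group activates. The fallback sets out from 13 and comes back at 14 without hydrogen: BCl3 with pentamethylbenzene as cation scavenger in CH2Cl2 at −78 °C cleaves aryl benzyl ethers by a Lewis-acid pathway. No new compound arises on this path; its entry is F0.

Further compounds
F1 | step 6 | racemic 2,6-cis 6-[3,4-bis(benzyloxy)-5-methoxyphenyl]-2-{2-[4-(benzyloxy)-3-methoxyphenyl]ethyl}oxan-4-one (relative configuration shown) | COc1cc(CC[C@H]2CC(=O)C[C@@H](c3cc(OCc4ccccc4)c(OCc4ccccc4)c(OC)c3)O2)ccc1OCc1ccccc1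
F2 | step 6 | racemic all-cis 6-[3,4-bis(benzyloxy)-5-methoxyphenyl]-2-{2-[4-(benzyloxy)-3-methoxyphenyl]ethyl}oxan-4-ol (relative configuration shown) | COc1cc(CC[C@H]2C[C@@H](O)C[C@@H](c3cc(OCc4ccccc4)c(OCc4ccccc4)c(OC)c3)O2)ccc1OCc1ccccc1
F3 | step 6 | (2S,4R,6S)-6-[3,4-bis(benzyloxy)-5-methoxyphenyl]-2-{2-[4-(benzyloxy)-3-methoxyphenyl]ethyl}oxan-4-yl (S)-2-methoxy-2-phenylacetate | COc1cc(CC[C@H]2C[C@@H](OC(=O)[C@@H](OC)c3ccccc3)C[C@@H](c3cc(OCc4ccccc4)c(OCc4ccccc4)c(OC)c3)O2)ccc1OCc1ccccc1
F4 | step 6 | (2R,4S,6R)-6-[3,4-bis(benzyloxy)-5-methoxyphenyl]-2-{2-[4-(benzyloxy)-3-methoxyphenyl]ethyl}oxan-4-yl (S)-2-methoxy-2-phenylacetate | COc1cc(CC[C@@H]2C[C@H](OC(=O)[C@@H](OC)c3ccccc3)C[C@H](c3cc(OCc4ccccc4)c(OCc4ccccc4)c(OC)c3)O2)ccc1OCc1ccccc1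
F5 | step 5 | 3-[3,4-bis(benzyloxy)-5-methoxyphenyl]-N-methoxy-N-methylprop-2-ynamide | CON(C)C(=O)C#Cc1cc(OCc2ccccc2)c(OCc2ccccc2)c(OC)c1
F6 | step 5 | lithium salt of the tetrahedral adduct of enolate 8 and amide F5 | CON(C)C(O[Li])(CC(=O)CCc1ccc(OCc2ccccc2)c(OC)c1)C#Cc1cc(OCc2ccccc2)c(OCc2ccccc2)c(OC)c1
F0 | step 8 | none | none
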